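**Retrosynthetic overview**
1. Target 28 ⇐ ester hydrolysis of 27 ⇐ cross-metathesis of 26 ⇐ dearomative aromatic Claisen rearrangement of the (S)-but-3-en-2-yl aryl ether of 23 (key step; chirality transfer sets the quaternary C6).
2. 23 ⇐ Negishi sp2–sp3 coupling of aryl iodide 13 with the alkylzinc from iodide 20; 20 ⇐ diethyl (R)-malate (Fráter–Seebach alkylation sets the side-chain centre).
3. Chromanone ring of 12 ⇐ Mitsunobu ether (inversion) of phenol 6 with hydroxy ester 8 (from tert-butyl (S)-3-hydroxybutanoate), then Friedel–Crafts acylation; C3 by equilibration to 2,3-trans.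
4. Aryl lactone 5 ⇐ phloroglucinol + methyl (2S,3R)-3-phenylglycidate (invertive Friedel–Crafts epoxide opening sets the benzylic centre), then SmI2 deoxygenation.
5. Ring order: temporary aryl δ-lactone (step 1) → dihydropyranone ring (step 6) → lactone opened (step 13) → carbocycle dearomatised to the 6,6-disubstituted triketone (step 14).

Assumption: the target is one enol tautomer of a cyclic β-triketone and is made as that equilibrating compound; 2, 7, 14, 15 and 24 are taken as commercial in the stated form.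

**Step 1**
Reactants: 1 phloroglucinol; 2 methyl (2S,3R)-3-phenyloxirane-2-carboxylate
Product: 4 (3S,4R)-3,5,7-trihydroxy-4-phenylchroman-2-one, via open hydroxy ester 3 (not isolated)
Conditions: 1 (3 equiv), Sc(OTf)3 (5 mol %), (CF3)2CHOH, 0 → 25 °C; then TsOH (10 mol %), PhMe, 80 °C
Reagents that add atoms: none
Why: Friedel–Crafts epoxide opening in which the symmetric arene attacks the benzylic epoxide carbon SN2-like with inversion, so the purchased C3 centre becomes the (R)-benzylic centre, followed by lactonisation onto either of two equivalent ortho-hydroxyls.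

**Step 2**
Reactants: 4 (3S,4R)-3,5,7-trihydroxy-4-phenylchroman-2-one
Product: 5 (4R)-5,7-dihydroxy-4-phenylchroman-2-one
Conditions: SmI2 (3 equiv), THF/HMPA, HOCH2CH2OH, 25 °C
Reagents that add atoms: none
Why: SmI2 reduction of the α-hydroxy lactone (electron transfer, C–O cleavage, protonation of the samarium enolate) removes the C3 hydroxyl without touching the benzylic centre.

**Step 3**
Reactants: 5 (4R)-5,7-dihydroxy-4-phenylchroman-2-one
Product: 6 tert-butyl (4R)-5-hydroxy-2-oxo-4-phenylchroman-7-yl carbonate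
Conditions: Boc2O (1.05 equiv), DMAP (5 mol %), MeCN, 0 °C
Reagents that add atoms: di-tert-butyl dicarbonate, CC(C)(C)OC(=O)OC(=O)OC(C)(C)C
Why: Selective O-acylation of the unhindered 7-OH (the 5-OH sits next to the carbon carrying C4) leaves only the 5-OH free for step 5.

**Step 4**
Reactants: 7 tert-butyl (3S)-3-hydroxybutanoate
Product: 8 tert-butyl (2S,3S)-3-hydroxy-2-methylbutanoate
Conditions: LiN(iPr)2 (2.2 equiv), THF, −78 → −20 °C; MeI, DMPU, −78 → 0 °C; AcOH
Reagents that add atoms: iodomethane, CI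
Why: Fráter–Seebach alkylation, in which the alkoxide-enolate dianion is methylated anti to the C3 oxygen, so the purchased centre controls the new one (2,3-anti).

**Step 5**
Reactants: 6 tert-butyl (4R)-5-hydroxy-2-oxo-4-phenylchroman-7-yl carbonate; 8 tert-butyl (2S,3S)-3-hydroxy-2-methylbutanoate
Product: 9 tert-butyl (2S,3R)-3-{[(4R)-7-(tert-butoxycarbonyloxy)-2-oxo-4-phenylchroman-5-yl]oxy}-2-methylbutanoate
Conditions: PPh3, DIAD, THF, 0 → 40 °C
Reagents that add atoms: none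
Why: Mitsunobu etherification of the only free phenol proceeds by SN2 with inversion at the carbinol carbon, turning the purchased (S)-carbinol into the (R)-aryl ether that becomes chromanone C2.

**Step 6**
Reactants: 9 tert-butyl (2S,3R)-3-{[(4R)-7-(tert-butoxycarbonyloxy)-2-oxo-4-phenylchroman-5-yl]oxy}-2-methylbutanoate
Product: 12 (2R,3R,10R)-5-hydroxy-2,3-dimethyl-10-phenyl-2,3,9,10-tetrahydro-4H,8H-pyrano[2,3-f]chromene-4,8-dione, via aryloxy acid 10 (not isolated), via cis-chromanone 11 (not isolated)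
Conditions: TFA, CH2Cl2, 0 → 25 °C; evaporate; P2O5 in MeSO3H (1:10 w/w), 40 °C; then Et3N (0.2 equiv), CH2Cl2, 25 °C
Reagents that add atoms: none
Why: Acidolysis frees the acid and the 7-OH, the intramolecular Friedel–Crafts acylation can only close at the one ortho C–H of the ether oxygen, and the α-keto centre C3 then epimerises by enolisation to the more stable 2,3-trans chromanone dictated by C2.

**Step 7**
Reactants: 12 (2R,3R,10R)-5-hydroxy-2,3-dimethyl-10-phenyl-2,3,9,10-tetrahydro-4H,8H-pyrano[2,3-f]chromene-4,8-dione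
Product: 13 (2R,3R,10R)-5-hydroxy-6-iodo-2,3-dimethyl-10-phenyl-2,3,9,10-tetrahydro-4H,8H-pyrano[2,3-f]chromene-4,8-dione
Conditions: NIS (1.05 equiv), DMF, 0 → 25 °C
Reagents that add atoms: N-iodosuccinimide, O=C1CCC(=O)N1I
Why: Electrophilic aromatic iodination at the single remaining aromatic C–H, which is activated by three oxygen substituents.

**Step 8**
Reactants: 14 diethyl (2R)-2-hydroxybutanedioate; 15 4-iodo-2-methylbut-1-ene
Product: 16 diethyl (2R,3S)-2-hydroxy-3-(3-methylbut-3-en-1-yl)butanedioate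
Conditions: LiN(iPr)2 (2.1 equiv), THF, −78 → −15 °C; 15, DMPU, −78 → 0 °C; AcOH
Reagents that add atoms: none
Why: Fráter–Seebach alkylation of the malate dianion anti to the alkoxide sets the new C3 centre from the purchased C2 centre.

**Step 9**
Reactants: 16 diethyl (2R,3S)-2-hydroxy-3-(3-methylbut-3-en-1-yl)butanedioate
Product: 17 (2R,3R)-3-(3-methylbut-3-en-1-yl)butane-1,2,4-triol
Conditions: LiAlH4, THF, 0 → 65 °C; then H2O
Reagents that add atoms: none
Why: Hydride reduction of both esters to primary alcohols leaves the stereocentres and the isolated alkene untouched.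

**Step 10**
Reactants: 17 (2R,3R)-3-(3-methylbut-3-en-1-yl)butane-1,2,4-triol
Product: 18 (2R)-2-(hydroxymethyl)-5-methylhex-5-enal
Conditions: NaIO4, THF/H2O (pH 7), 0 °C
Reagents that add atoms: none
Why: Periodate glycol cleavage removes C1 as formaldehyde and turns the former malate carbinol carbon into the aldehyde, leaving the alkylated centre as the only stereocentre.

**Step 11**
Reactants: 18 (2R)-2-(hydroxymethyl)-5-methylhex-5-enal
Product: 19 (2S)-5-methyl-2-(2-methylprop-1-en-1-yl)hex-5-en-1-ol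
Conditions: iPrPPh3I (2.2 equiv), n-BuLi, THF, 0 °C; then 18, −78 → 0 °C
Reagents that add atoms: isopropyltriphenylphosphonium iodide, CC(C)[P+](c1ccccc1)(c1ccccc1)c1ccccc1.[I-]
Why: Wittig olefination with the non-stabilised isopropylidene ylide at low temperature outruns enolisation of the α-branched aldehyde and installs the 2-methylprop-1-enyl group with the stereocentre intact.

**Step 12**
Reactants: 19 (2S)-5-methyl-2-(2-methylprop-1-en-1-yl)hex-5-en-1-ol
Product: 20 (5S)-5-(iodomethyl)-2,7-dimethylocta-1,6-diene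
Conditions: I2, PPh3, imidazole, CH2Cl2, 0 °C
Reagents that add atoms: iodine, II
Why: Appel-type iodination converts the primary alcohol into the iodide by SN2 at CH2, one carbon away from the stereocentre.

**Step 13**
Reactants: 20 (5S)-5-(iodomethyl)-2,7-dimethylocta-1,6-diene; 13 (2R,3R,10R)-5-hydroxy-6-iodo-2,3-dimethyl-10-phenyl-2,3,9,10-tetrahydro-4H,8H-pyrano[2,3-f]chromene-4,8-dione
Product: 23 methyl (3R)-3-{(2R,3R)-5,7-dihydroxy-2,3-dimethyl-6-[(2R)-5-methyl-2-(2-methylprop-1-en-1-yl)hex-5-en-1-yl]-4-oxochroman-8-yl}-3-phenylpropanoate, via alkylzinc iodide 21 (not isolated), via coupled aryl lactone 22 (not isolated)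
Conditions: 20 (2 equiv), Zn dust, LiCl, THF, 35 °C; then 13, Pd(OAc)2 (5 mol %), SPhos (10 mol %), THF, 25 → 45 °C; then MeOH, Et3N (cat.), 40 °C
Reagents that add atoms: methanol, CO
Why: Zinc insertion gives a primary alkylzinc whose stereocentre is β to the metal, Pd-catalysed Negishi coupling joins it to the aryl iodide (the chelated phenol is tolerated), and base-catalysed methanolysis opens the aryl lactone to free the 7-OH.

**Step 14**
Reactants: 23 methyl (3R)-3-{(2R,3R)-5,7-dihydroxy-2,3-dimethyl-6-[(2R)-5-methyl-2-(2-methylprop-1-en-1-yl)hex-5-en-1-yl]-4-oxochroman-8-yl}-3-phenylpropanoate; 24 (2R)-but-3-en-2-ol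
Product: 26 methyl (3R)-3-{(2R,3R,6R)-6-[(2E)-but-2-en-1-yl]-4-hydroxy-2,3-dimethyl-6-[(2R)-5-methyl-2-(2-methylprop-1-en-1-yl)hex-5-en-1-yl]-5,7-dioxo-2,3,6,7-tetrahydro-5H-chromen-8-yl}-3-phenylpropanoate, via allyl aryl ether 25 (not isolated)
Conditions: PPh3, DIAD, PhMe (3 M, sonication), 0 → 25 °C; then 110 °C
Reagents that add atoms: none
Why: Mitsunobu etherification (inversion) of the non-chelated 7-OH is followed by a dearomative aromatic Claisen ([3,3]-sigmatropic) rearrangement to the less hindered ortho carbon C6 through a chair transition state with the methyl group equatorial, which transfers the ether stereocentre to the new quaternary carbon, and enolisation of the resulting β-diketone makes it irreversible.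

**Step 15**
Reactants: 26 methyl (3R)-3-{(2R,3R,6R)-6-[(2E)-but-2-en-1-yl]-4-hydroxy-2,3-dimethyl-6-[(2R)-5-methyl-2-(2-methylprop-1-en-1-yl)hex-5-en-1-yl]-5,7-dioxo-2,3,6,7-tetrahydro-5H-chromen-8-yl}-3-phenylpropanoate
Product: 27 methyl (3R)-3-{(2R,3R,6S)-4-hydroxy-2,3-dimethyl-6-(3-methylbut-2-en-1-yl)-6-[(2R)-5-methyl-2-(2-methylprop-1-en-1-yl)hex-5-en-1-yl]-5,7-dioxo-2,3,6,7-tetrahydro-5H-chromen-8-yl}-3-phenylpropanoate
Conditions: second-generation Grubbs catalyst RuCl2(=CHPh)(PCy3)(H2IMes) (10 mol %), 2-methylbut-2-ene/CH2Cl2, 40 °C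
Reagents that add atoms: 2-methylbut-2-ene, CC=C(C)C
Why: Olefin cross-metathesis with excess 2-methylbut-2-ene swaps the methyl-bearing end of the disubstituted crotyl alkene for an isopropylidene group to give the prenyl group, while the more hindered trisubstituted and 1,1-disubstituted alkenes react more slowly.

**Step 16**
Reactants: 27 methyl (3R)-3-{(2R,3R,6S)-4-hydroxy-2,3-dimethyl-6-(3-methylbut-2-en-1-yl)-6-[(2R)-5-methyl-2-(2-methylprop-1-en-1-yl)hex-5-en-1-yl]-5,7-dioxo-2,3,6,7-tetrahydro-5H-chromen-8-yl}-3-phenylpropanoate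
Product: 28 (3R)-3-{(2R,3R,6S)-4-hydroxy-2,3-dimethyl-6-(3-methylbut-2-en-1-yl)-6-[(2R)-5-methyl-2-(2-methylprop-1-en-1-yl)hex-5-en-1-yl]-5,7-dioxo-2,3,6,7-tetrahydro-5H-chromen-8-yl}-3-phenylpropanoic acid
Conditions: LiOH (4 equiv), THF/H2O, 0 → 25 °C; then aq. HCl to pH 3
Reagents that add atoms: lithium hydroxide, [Li+].[OH-]
Why: Saponification of the methyl ester, during which the enolised triketone sits as its anion and shields C2/C3 from further deprotonation, followed by acidification.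

**Compound list**
1 | phloroglucinol (benzene-1,3,5-triol) | Oc1cc(O)cc(O)c1 | starting material
2 | methyl (2S,3R)-3-phenyloxirane-2-carboxylate | COC(=O)[C@H]1O[C@@H]1c1ccccc1 | starting material
3 | methyl (2S,3R)-2-hydroxy-3-phenyl-3-(2,4,6-trihydroxyphenyl)propanoate | COC(=O)[C@@H](O)[C@H](c1ccccc1)c1c(O)cc(O)cc1O | intermediate
4 | (3S,4R)-3,5,7-trihydroxy-4-phenylchroman-2-one | O=C1[C@@H](O)[C@H](c2ccccc2)c2c(O)cc(O)cc2O1 | intermediate
5 | (4R)-5,7-dihydroxy-4-phenylchroman-2-one | O=C1C[C@H](c2ccccc2)c2c(O)cc(O)cc2O1 | intermediate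
6 | tert-butyl (4R)-5-hydroxy-2-oxo-4-phenylchroman-7-yl carbonate | O=C1C[C@H](c2ccccc2)c2c(O)cc(OC(=O)OC(C)(C)C)cc2O1 | intermediate
7 | tert-butyl (3S)-3-hydroxybutanoate | CC(C)(C)OC(=O)C[C@H](C)O | starting material
8 | tert-butyl (2S,3S)-3-hydroxy-2-methylbutanoate | CC(C)(C)OC(=O)[C@@H](C)[C@H](C)O | intermediate
9 | tert-butyl (2S,3R)-3-{[(4R)-7-(tert-butoxycarbonyloxy)-2-oxo-4-phenylchroman-5-yl]oxy}-2-methylbutanoate | CC(C)(C)OC(=O)[C@@H](C)[C@@H](C)Oc1cc(OC(=O)OC(C)(C)C)cc2OC(=O)C[C@H](c3ccccc3)c12 | intermediate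
10 | (2S,3R)-3-{[(4R)-7-hydroxy-2-oxo-4-phenylchroman-5-yl]oxy}-2-methylbutanoic acid | OC(=O)[C@@H](C)[C@@H](C)Oc1cc(O)cc2OC(=O)C[C@H](c3ccccc3)c12 | intermediate
11 | (2R,3S,10R)-5-hydroxy-2,3-dimethyl-10-phenyl-2,3,9,10-tetrahydro-4H,8H-pyrano[2,3-f]chromene-4,8-dione (2,3-cis) | c1c(O)c2C(=O)[C@@H](C)[C@@H](C)Oc2c2[C@@H](c3ccccc3)CC(=O)Oc12 | intermediate
12 | (2R,3R,10R)-5-hydroxy-2,3-dimethyl-10-phenyl-2,3,9,10-tetrahydro-4H,8H-pyrano[2,3-f]chromene-4,8-dione (2,3-trans) | c1c(O)c2C(=O)[C@H](C)[C@@H](C)Oc2c2[C@@H](c3ccccc3)CC(=O)Oc12 | intermediate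
13 | (2R,3R,10R)-5-hydroxy-6-iodo-2,3-dimethyl-10-phenyl-2,3,9,10-tetrahydro-4H,8H-pyrano[2,3-f]chromene-4,8-dione | Ic1c(O)c2C(=O)[C@H](C)[C@@H](C)Oc2c2[C@@H](c3ccccc3)CC(=O)Oc12 | intermediate
14 | diethyl (2R)-2-hydroxybutanedioate (diethyl (R)-malate) | CCOC(=O)C[C@@H](O)C(=O)OCC | starting material
15 | 4-iodo-2-methylbut-1-ene | C=C(C)CCI | starting material
16 | diethyl (2R,3S)-2-hydroxy-3-(3-methylbut-3-en-1-yl)butanedioate | C=C(C)CC[C@@H]([C@@H](O)C(=O)OCC)C(=O)OCC | intermediate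
17 | (2R,3R)-3-(3-methylbut-3-en-1-yl)butane-1,2,4-triol | C=C(C)CC[C@@H]([C@@H](O)CO)CO | intermediate
18 | (2R)-2-(hydroxymethyl)-5-methylhex-5-enal | C=C(C)CC[C@@H](C=O)CO | intermediate
19 | (2S)-5-methyl-2-(2-methylprop-1-en-1-yl)hex-5-en-1-ol | C=C(C)CC[C@@H](C=C(C)C)CO | intermediate
20 | (5S)-5-(iodomethyl)-2,7-dimethylocta-1,6-diene | C=C(C)CC[C@@H](C=C(C)C)CI | intermediate
21 | [(2S)-5-methyl-2-(2-methylprop-1-en-1-yl)hex-5-en-1-yl]zinc iodide | C=C(C)CC[C@@H](C=C(C)C)C[Zn]I | intermediate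
22 | (2R,3R,10R)-5-hydroxy-2,3-dimethyl-6-[(2R)-5-methyl-2-(2-methylprop-1-en-1-yl)hex-5-en-1-yl]-10-phenyl-2,3,9,10-tetrahydro-4H,8H-pyrano[2,3-f]chromene-4,8-dione | C=C(C)CC[C@@H](C=C(C)C)Cc1c(O)c2C(=O)[C@H](C)[C@@H](C)Oc2c2[C@@H](c3ccccc3)CC(=O)Oc12 | intermediate
23 | methyl (3R)-3-{(2R,3R)-5,7-dihydroxy-2,3-dimethyl-6-[(2R)-5-methyl-2-(2-methylprop-1-en-1-yl)hex-5-en-1-yl]-4-oxochroman-8-yl}-3-phenylpropanoate | C=C(C)CC[C@@H](C=C(C)C)Cc1c(O)c2C(=O)[C@H](C)[C@@H](C)Oc2c([C@@H](c2ccccc2)CC(=O)OC)c1O | intermediate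
24 | (2R)-but-3-en-2-ol | C=C[C@@H](C)O | starting material
25 | methyl (3R)-3-{(2R,3R)-7-[(2S)-but-3-en-2-yloxy]-5-hydroxy-2,3-dimethyl-6-[(2R)-5-methyl-2-(2-methylprop-1-en-1-yl)hex-5-en-1-yl]-4-oxochroman-8-yl}-3-phenylpropanoate | C=C(C)CC[C@@H](C=C(C)C)Cc1c(O)c2C(=O)[C@H](C)[C@@H](C)Oc2c([C@@H](c2ccccc2)CC(=O)OC)c1O[C@@H](C)C=C | intermediate
26 | methyl (3R)-3-{(2R,3R,6R)-6-[(2E)-but-2-en-1-yl]-4-hydroxy-2,3-dimethyl-6-[(2R)-5-methyl-2-(2-methylprop-1-en-1-yl)hex-5-en-1-yl]-5,7-dioxo-2,3,6,7-tetrahydro-5H-chromen-8-yl}-3-phenylpropanoate | C=C(C)CC[C@@H](C=C(C)C)C[C@@]1(C/C=C/C)C(=O)C2=C(O)[C@H](C)[C@@H](C)OC2=C([C@H](CC(=O)OC)c2ccccc2)C1=O | intermediate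
27 | methyl (3R)-3-{(2R,3R,6S)-4-hydroxy-2,3-dimethyl-6-(3-methylbut-2-en-1-yl)-6-[(2R)-5-methyl-2-(2-methylprop-1-en-1-yl)hex-5-en-1-yl]-5,7-dioxo-2,3,6,7-tetrahydro-5H-chromen-8-yl}-3-phenylpropanoate | C=C(C)CC[C@@H](C=C(C)C)C[C@@]1(CC=C(C)C)C(=O)C2=C(O)[C@H](C)[C@@H](C)OC2=C([C@H](CC(=O)OC)c2ccccc2)C1=O | intermediate
28 | (3R)-3-{(2R,3R,6S)-4-hydroxy-2,3-dimethyl-6-(3-methylbut-2-en-1-yl)-6-[(2R)-5-methyl-2-(2-methylprop-1-en-1-yl)hex-5-en-1-yl]-5,7-dioxo-2,3,6,7-tetrahydro-5H-chromen-8-yl}-3-phenylpropanoic acid | C=C(C)CC[C@@H](C=C(C)C)C[C@@]1(CC=C(C)C)C(=O)C2=C(O)[C@H](C)[C@@H](C)OC2=C([C@H](CC(=O)O)c2ccccc2)C1=O | target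

**Totals**
Total steps: 16. Longest linear sequence: 10 steps (1, 2, 3, 5, 6, 7, 13, 14, 15, 16 from phloroglucinol).

**Steps most likely to fail**

Step 5. The alcohol 8 is α-branched and the phenol of 6 is flanked by the C4-bearing ring carbon, so elimination of 8 to the tiglate can outrun the SN2 etherification. Fallback, setting out from 8 (and using 6) and coming back at 12: 8 is cleaved with TFA to (2S,3S)-3-hydroxy-2-methylbutanoic acid F1. F1 is closed with PhSO2Cl/pyridine at 0 °C (carboxyl activation, retention) to (3S,4S)-3,4-dimethyloxetan-2-one F2. The caesium phenoxide of 6 (Cs2CO3, DMF) opens F2 at C4 by alkyl–oxygen cleavage (SN2, inversion) to give (2S,3R)-3-{[(4R)-7-(tert-butoxycarbonyloxy)-2-oxo-4-phenylchroman-5-yl]oxy}-2-methylbutanoic acid F3. F3 is taken through the acid treatment of step 6 to 12.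

Step 14. The phenol to be etherified carries two ortho substituents, a second (chelated) hydroxyl is present, and a secondary allylic alcohol can react SN2′; any of these lowers yield or stereochemical fidelity at C6. Fallback, setting out from 23 and coming back at 27: O-alkylation with tert-butyl 2-methylbut-3-en-2-yl carbonate (C=CC(C)(C)OC(=O)OC(C)(C)C) and Pd(PPh3)4 in THF gives methyl (3R)-3-{(2R,3R)-5-hydroxy-2,3-dimethyl-7-[(2-methylbut-3-en-2-yl)oxy]-6-[(2R)-5-methyl-2-(2-methylprop-1-en-1-yl)hex-5-en-1-yl]-4-oxochroman-8-yl}-3-phenylpropanoate F4. Heating F4 in toluene at 110 °C effects the same dearomative Claisen rearrangement and delivers the prenyl group directly, so 27 is reached without steps 14 and 15. This gives up chirality transfer; the two C6 epimers are separated by preparative HPLC.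

Step 15. Ring-closing metathesis between the crotyl group and the 2-methylprop-1-enyl group on the neighbouring chain (six-membered ring, geminal substitution) can compete with the cross-metathesis. Fallback, setting out from 23 and coming back at 27: direct alkylative dearomatisation, in which the dianion of 23 (LiN(SiMe3)2, THF/PhMe, 0 °C) is C-alkylated at C6 with prenyl bromide (CC(C)=CCBr). No metathesis and no new intermediate is involved; the C6 epimers (about 1:1) are separated by preparative HPLC.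

**Further compounds**
F1 | step 5 | (2S,3S)-3-hydroxy-2-methylbutanoic acid | OC(=O)[C@@H](C)[C@H](C)O
F2 | step 5 | (3S,4S)-3,4-dimethyloxetan-2-one | O=C1O[C@@H](C)[C@@H]1C
F3 | step 5 | (2S,3R)-3-{[(4R)-7-(tert-butoxycarbonyloxy)-2-oxo-4-phenylchroman-5-yl]oxy}-2-methylbutanoic acid | OC(=O)[C@@H](C)[C@@H](C)Oc1cc(OC(=O)OC(C)(C)C)cc2OC(=O)C[C@H](c3ccccc3)c12
F4 | step 14 | methyl (3R)-3-{(2R,3R)-5-hydroxy-2,3-dimethyl-7-[(2-methylbut-3-en-2-yl)oxy]-6-[(2R)-5-methyl-2-(2-methylprop-1-en-1-yl)hex-5-en-1-yl]-4-oxochroman-8-yl}-3-phenylpropanoate | C=C(C)CC[C@@H](C=C(C)C)Cc1c(O)c2C(=O)[C@H](C)[C@@H](C)Oc2c([C@@H](c2ccccc2)CC(=O)OC)c1OC(C)(C)C=C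
F0 | step 15 | none | none
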